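**Retrosynthetic overview**
1. The butenolide, the only ring, is opened at its O1–C5 bond. It comes from 5-exo-dig iodolactonisation of (2E)-3-bromo-2-[(1R)-1-hydroxybutyl]pent-2-en-4-ynoic acid, where anti addition of O and I gives the (E)-iodomethylidene group.
2. The acid comes from its methyl ester, which carries a Me3Si cap on the alkyne. One hydroxide treatment removes both.
3. The bromo-enynoate is cut at C3–Br and C2–C1′. It comes from an asymmetric three-component bromo-aldol of a silyl-capped penta-2,4-diynoate, Me3SiBr and butanal, which sets the (R)-carbinol and the tetrasubstituted alkene.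
4. The diynoate comes from 1,4-bis(trimethylsilyl)buta-1,3-diyne and methyl chloroformate.
5. Ring order: one ring only, closed in the last step.

Assumption: the (S)-configured oxazaborolidinium salt is taken to leave the Si face of a bound aldehyde open, as in its accepted binding model; if the first run gives the (S)-alcohol, the mirror-image salt from D-proline is used with nothing else changed.

**Route**

Step 1
Reactants: 1 1,4-bis(trimethylsilyl)buta-1,3-diyne; 2 methyl chloroformate
Product: 4 methyl 5-(trimethylsilyl)penta-2,4-diynoate, via lithium (trimethylsilyl)butadiynide 3 (not isolated)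
Conditions: MeLi·LiBr (1.0 equiv), THF/Et2O, 0 °C to rt, 3 h; then 2, −78 to 0 °C
Reagents that add atoms: none
Why: MeLi·LiBr removes only one silyl group of the symmetric diyne, and the resulting lithium acetylide is C-acylated by the chloroformate (acetylide acylation), with no stereocentre involved.

Step 2
Reactants: 4 methyl 5-(trimethylsilyl)penta-2,4-diynoate; 5 butanal
Product: 8 methyl (2E)-3-bromo-2-[(1R)-1-hydroxybutyl]-5-(trimethylsilyl)pent-2-en-4-ynoate, via silyl allenolate 6 (not isolated), via O-trimethylsilyl ether 7 (not isolated)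
Conditions: Me3SiBr (1.3 equiv), (S)-3,3-diphenyl-1-(2-methylphenyl)tetrahydro-1H,3H-pyrrolo[1,2-c][1,3,2]oxazaborole·HN(SO2CF3)2 (20 mol %), CH2Cl2, −78 to −40 °C; then 1 M HCl, THF, 0 °C
Reagents that add atoms: bromotrimethylsilane, C[Si](C)(C)Br
Why: Proposed new method: bromide from Me3SiBr adds 1,4 to the diynoate (the silyl cap blocks the 1,6 site) to give the β-bromo silyl allenolate 6, which attacks butanal bound to the chiral oxazaborolidinium cation in a Mukaiyama-type aldol within the plane of the C3 substituents; the formyl C–H···O contact and the aryl group covering the Re face direct attack to the Si face and set (R), and the aldehyde–catalyst complex passes the compact Br rather than the long silylethynyl rod, so carbinol and Br end up cis (2E), which is also the isomer that keeps the ester conjugated next to the slim alkyne; the closest known reaction type is the catalytic asymmetric three-component halo-aldol (β-iodo Morita–Baylis–Hillman) coupling of propiolates, Me3SiI and aldehydes, which has not been shown with bromide or with a β-substituted diynyl acceptor.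

Step 3
Reactants: 8 methyl (2E)-3-bromo-2-[(1R)-1-hydroxybutyl]-5-(trimethylsilyl)pent-2-en-4-ynoate
Product: 9 (2E)-3-bromo-2-[(1R)-1-hydroxybutyl]pent-2-en-4-ynoic acid
Conditions: LiOH (3 equiv), THF/H2O 3:1, 0 °C to rt; then 1 M HCl to pH 3
Reagents that add atoms: lithium hydroxide, [Li+].[OH-]
Why: Ester saponification and hydroxide-induced protodesilylation of the alkynylsilane run in one pot, and these mild conditions offer no pathway that changes the tetrasubstituted bromoalkene or the carbinol stereocentre.

Step 4
Reactants: 9 (2E)-3-bromo-2-[(1R)-1-hydroxybutyl]pent-2-en-4-ynoic acid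
Product: 10 (5E)-4-bromo-3-[(1R)-1-hydroxybutyl]-5-(iodomethylidene)furan-2(5H)-one
Conditions: I2 (1.2 equiv), NaHCO3 (3 equiv), MeCN, 0 °C, dark, 1 h; aq Na2S2O3 quench
Reagents that add atoms: iodine, II
Why: In this iodolactonisation the carboxylate, held cis to the alkyne by the 2E alkene, attacks the internal (Markovnikov) carbon of the iodonium-activated terminal alkyne in 5-exo-dig mode, anti addition of O and I fixes the (E)-iodomethylidene geometry, and the hydroxyl, which lies trans to the alkyne, cannot compete.

**Compound list**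
1 | 1,4-bis(trimethylsilyl)buta-1,3-diyne | C[Si](C)(C)C#CC#C[Si](C)(C)C | starting material
2 | methyl chloroformate | COC(=O)Cl | starting material
3 | lithium 4-(trimethylsilyl)buta-1,3-diyn-1-ide | [Li]C#CC#C[Si](C)(C)C | intermediate
4 | methyl 5-(trimethylsilyl)penta-2,4-diynoate | COC(=O)C#CC#C[Si](C)(C)C | intermediate
5 | butanal | CCCC=O | starting material
6 | {[3-bromo-1-methoxy-5-(trimethylsilyl)penta-1,2-dien-4-yn-1-yl]oxy}(trimethyl)silane | COC(O[Si](C)(C)C)=C=C(Br)C#C[Si](C)(C)C | intermediate
7 | methyl (2E)-3-bromo-5-(trimethylsilyl)-2-{(1R)-1-[(trimethylsilyl)oxy]butyl}pent-2-en-4-ynoate | CCC[C@@H](O[Si](C)(C)C)/C(C(=O)OC)=C(\Br)C#C[Si](C)(C)C | intermediate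
8 | methyl (2E)-3-bromo-2-[(1R)-1-hydroxybutyl]-5-(trimethylsilyl)pent-2-en-4-ynoate | CCC[C@@H](O)/C(C(=O)OC)=C(\Br)C#C[Si](C)(C)C | intermediate
9 | (2E)-3-bromo-2-[(1R)-1-hydroxybutyl]pent-2-en-4-ynoic acid | CCC[C@@H](O)/C(C(=O)O)=C(\Br)C#C | intermediate
10 | (5E)-4-bromo-3-[(1R)-1-hydroxybutyl]-5-(iodomethylidene)furan-2(5H)-one | CCC[C@@H](O)C1=C(Br)/C(=C\I)OC1=O | target

**Totals**
Total step count: 4. Longest linear sequence: 4 steps (1 → 4 → 8 → 9 → 10).

**Three steps most likely to fail**

Step 2 (the proposed new step). Bromide transfer from Me3SiBr may be sluggish. Some 1,6-addition may occur. The alkene may form partly as the 2Z isomer, which cannot lactonise. The ee with a linear aldehyde may be modest.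

The fallback uses known chemistry only. It sets out from 3 and returns at 9.
- Acetylide 3 is acylated with N-methoxy-N-methylbutanamide to 1-(trimethylsilyl)octa-1,3-diyn-5-one F1.
- Noyori transfer hydrogenation with RuCl(p-cymene)[(R,R)-TsDPEN] in i-PrOH gives (5R)-1-(trimethylsilyl)octa-1,3-diyn-5-ol F2.
- Hydroxyl-directed anti-carbomagnesiation with CH2=CHMgCl puts the vinyl group on the alkyne carbon next to the carbinol and holds Mg cis to the alkoxide. This gives (5R)-4-ethenyl-5-propyl-3-[(trimethylsilyl)ethynyl]-2,5-dihydro-1,2-oxamagnesole F3.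
- NBS converts F3 with retention into (3Z,5R)-3-bromo-4-ethenyl-1-(trimethylsilyl)oct-3-en-1-yn-5-ol F4.
- OsO4/NaIO4 cleaves only the monosubstituted vinyl group to (2E)-3-bromo-2-[(1R)-1-hydroxybutyl]-5-(trimethylsilyl)pent-2-en-4-ynal F5.
- NaClO2/NaH2PO4 oxidation gives (2E)-3-bromo-2-[(1R)-1-hydroxybutyl]-5-(trimethylsilyl)pent-2-en-4-ynoic acid F6.
- K2CO3 in MeOH removes the silyl cap to give 9.

In this fallback the stereocentre comes from ketone reduction and the alkene geometry from the magnesium chelate.

Step 3. The ester sits on a tetrasubstituted alkene and may hydrolyse slowly. Meanwhile hydroxide can attack the vinylogous acyl bromide carbon or the freed terminal enynoate.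

The fallback sets out from 8 and returns at 10. K2CO3 in MeOH removes only the silyl cap to give methyl (2E)-3-bromo-2-[(1R)-1-hydroxybutyl]pent-2-en-4-ynoate F7. The ester itself is then cyclised with I2 in CH2Cl2. This is an electrophilic cyclisation through the ester carbonyl oxygen, and iodide demethylates the resulting oxonium ion. No free acid and no hydroxide are needed.

Step 4. Closure may leak into the 6-endo mode, giving a 5-iodo-2-pyranone. Iodine and light may also erode the crowded E alkene towards Z.

The fallback sets out from 9 and returns at 10. Oxymercuration with Hg(O2CCF3)2 is strictly Markovnikov, anti and 5-exo. After exchange with aqueous NaCl it gives (5E)-4-bromo-5-[(chloromercurio)methylidene]-3-[(1R)-1-hydroxybutyl]furan-2(5H)-one F8. One equivalent of I2 at 0 °C in the dark then replaces mercury with retention. Ring size is fixed before any iodine is present.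

**Further compounds**
F1 | step 2 | 1-(trimethylsilyl)octa-1,3-diyn-5-one | CCCC(=O)C#CC#C[Si](C)(C)C
F2 | step 2 | (5R)-1-(trimethylsilyl)octa-1,3-diyn-5-ol | CCC[C@@H](O)C#CC#C[Si](C)(C)C
F3 | step 2 | (5R)-4-ethenyl-5-propyl-3-[(trimethylsilyl)ethynyl]-2,5-dihydro-1,2-oxamagnesole | CCC[C@H]1O[Mg]C(C#C[Si](C)(C)C)=C1C=C
F4 | step 2 | (3Z,5R)-3-bromo-4-ethenyl-1-(trimethylsilyl)oct-3-en-1-yn-5-ol | CCC[C@@H](O)/C(C=C)=C(\Br)C#C[Si](C)(C)C
F5 | step 2 | (2E)-3-bromo-2-[(1R)-1-hydroxybutyl]-5-(trimethylsilyl)pent-2-en-4-ynal | CCC[C@@H](O)/C(C=O)=C(\Br)C#C[Si](C)(C)C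
F6 | step 2 | (2E)-3-bromo-2-[(1R)-1-hydroxybutyl]-5-(trimethylsilyl)pent-2-en-4-ynoic acid | CCC[C@@H](O)/C(C(=O)O)=C(\Br)C#C[Si](C)(C)C
F7 | step 3 | methyl (2E)-3-bromo-2-[(1R)-1-hydroxybutyl]pent-2-en-4-ynoate | CCC[C@@H](O)/C(C(=O)OC)=C(\Br)C#C
F8 | step 4 | (5E)-4-bromo-5-[(chloromercurio)methylidene]-3-[(1R)-1-hydroxybutyl]furan-2(5H)-one | CCC[C@@H](O)C1=C(Br)/C(=C\[Hg]Cl)OC1=O
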